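Ring numbering used: C1 (OAc), C2=C3(Me), C4 (OH), C5, C6=C7(Me), C8, C9 (OBz), C10 (i-Pr). The ten-membered carbocycle is closed last at C3–C4 by an intramolecular Ni/Cr (Nozaki–Hiyama–Kishi) addition of a (Z)-alkenyl iodide to an aldehyde. It exploits C4: the only free hydroxyl, allylic to the Z C2=C3 bond, so one operation forms the ring, the C4 stereocentre and the free OH with both esters already present. The precursor is an open-chain (Z,Z)-iodo aldehyde; its C6=C7 Z geometry comes from Birch dearomatisation/ozonolysis of 3-methylanisole, its C9/C10 centres from an auxiliary aldol, and C1 from an Evans–Tishchenko reduction that also installs the benzoate.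

Key step: step 15

Remark: the enantiomer of the chiral chromium ligand in step 15 is assumed to be selectable so that the alkenyl group adds to the Si face of the C4 aldehyde; the ligand's sense of induction is not assigned here.

Step 1
Reactants: 1 3-methylanisole
Product: 2 1-methoxy-5-methylcyclohexa-1,4-diene
Conditions: Li, NH3 (l), THF, t-BuOH, −78 to −33 °C; NH4Cl
Reagents that add atoms: none
Why: Birch reduction, in which the two donor-substituted carbons stay sp2, should give the non-conjugated 1,4-diene whose trisubstituted alkene is held cis by the ring.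

Step 2
Reactants: 2 1-methoxy-5-methylcyclohexa-1,4-diene
Product: 4 methyl (Z)-6-hydroxy-3-methylhex-3-enoate, via aldehyde ester 3 (not isolated)
Conditions: O3 (1.0 equiv), CH2Cl2/MeOH, pyridine (cat.), −78 °C; Me2S; then NaBH4, 0 °C
Reagents that add atoms: ozone, [O-][O+]=O
Why: Chemoselective ozonolysis of the electron-rich enol ether bond with reductive work-up should turn the methoxy carbon into the methyl ester and the CH carbon into the aldehyde (reduced in the same flask), leaving the ring-derived Z trisubstituted alkene intact.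

Step 3
Reactants: 4 methyl (Z)-6-hydroxy-3-methylhex-3-enoate
Product: 5 methyl (Z)-6-[(tert-butyldimethylsilyl)oxy]-3-methylhex-3-enoate
Conditions: TBSCl, imidazole, DMF, 0 °C to rt
Reagents that add atoms: tert-butyldimethylsilyl chloride, CC(C)(C)[Si](C)(C)Cl
Why: Silylation of the primary alcohol masks the future C4 aldehyde carbon through the basic and Lewis acidic steps that follow.

Step 4
Reactants: 5 methyl (Z)-6-[(tert-butyldimethylsilyl)oxy]-3-methylhex-3-enoate
Product: 6 (Z)-6-[(tert-butyldimethylsilyl)oxy]-3-methylhex-3-enal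
Conditions: DIBAL-H (1.05 equiv), CH2Cl2, −78 °C; Rochelle salt
Reagents that add atoms: none
Why: Partial ester reduction through the tetrahedral aluminium hemiacetal, stable at −78 °C, should stop at the β,γ-unsaturated aldehyde, which is used crude and kept away from base.

Step 5
Reactants: 7 (R)-4-benzyl-1,3-thiazolidine-2-thione, 8 3-methylbutanoyl chloride
Product: 9 (R)-1-(4-benzyl-2-thioxo-1,3-thiazolidin-3-yl)-3-methylbutan-1-one
Conditions: Et3N, DMAP (cat.), CH2Cl2, 0 °C
Reagents that add atoms: none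
Why: N-Acylation of the auxiliary gives the imide that carries ring C1, C10 and the isopropyl group.

Step 6
Reactants: 6 (Z)-6-[(tert-butyldimethylsilyl)oxy]-3-methylhex-3-enal, 9 (R)-1-(4-benzyl-2-thioxo-1,3-thiazolidin-3-yl)-3-methylbutan-1-one
Product: 10 (2R,3S,5Z)-1-[(R)-4-benzyl-2-thioxo-1,3-thiazolidin-3-yl]-8-[(tert-butyldimethylsilyl)oxy]-3-hydroxy-2-isopropyl-5-methyloct-5-en-1-one
Conditions: 9, TiCl4 (1.05 equiv), i-Pr2NEt (1.1 equiv), N-methyl-2-pyrrolidinone (1.0 equiv), CH2Cl2, 0 °C; then 6, 0 °C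
Reagents that add atoms: none
Why: Titanium enolate aldol addition of the N-acyl thiazolidinethione: the Z enolate should react through a non-chelated Zimmerman–Traxler chair on the face away from the benzyl group ("Evans syn"), setting the (2R,3S) pair, which becomes ring C10 and C9.

Step 7
Reactants: 10 (2R,3S,5Z)-1-[(R)-4-benzyl-2-thioxo-1,3-thiazolidin-3-yl]-8-[(tert-butyldimethylsilyl)oxy]-3-hydroxy-2-isopropyl-5-methyloct-5-en-1-one
Product: 11 (2R,3S,5Z)-8-[(tert-butyldimethylsilyl)oxy]-3-hydroxy-2-isopropyl-N-methoxy-N,5-dimethyloct-5-enamide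
Conditions: MeONHMe·HCl, imidazole, CH2Cl2, rt
Reagents that add atoms: N,O-dimethylhydroxylamine hydrochloride, CNOC.Cl
Why: Aminolysis of the activated N-acyl thiazolidinethione should give the Weinreb amide under near-neutral conditions that leave the β-hydroxyl and the α-centre untouched.

Step 8
Reactants: 11 (2R,3S,5Z)-8-[(tert-butyldimethylsilyl)oxy]-3-hydroxy-2-isopropyl-N-methoxy-N,5-dimethyloct-5-enamide
Product: 12 (5R,6S,8Z)-11-[(tert-butyldimethylsilyl)oxy]-6-hydroxy-5-isopropyl-8-methylundec-8-en-2-yn-4-one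
Conditions: 1-propynylmagnesium bromide (3.5 equiv), THF, −20 to 0 °C; aq. NH4Cl
Reagents that add atoms: 1-propynylmagnesium bromide, CC#C[Mg]Br
Why: Weinreb ketone synthesis: the chelated tetrahedral intermediate should prevent over-addition, and one extra equivalent of Grignard reagent is consumed by the free hydroxyl.

Step 9
Reactants: 12 (5R,6S,8Z)-11-[(tert-butyldimethylsilyl)oxy]-6-hydroxy-5-isopropyl-8-methylundec-8-en-2-yn-4-one
Product: 13 (4R,5S,6S,8Z)-11-[(tert-butyldimethylsilyl)oxy]-4-hydroxy-5-isopropyl-8-methylundec-8-en-2-yn-6-yl benzoate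
Conditions: PhCHO (6 equiv), SmI2 (0.3 equiv), THF, −10 °C
Reagents that add atoms: benzaldehyde, O=Cc1ccccc1
Why: Evans–Tishchenko reduction: the samarium-bound hemiacetal of benzaldehyde should deliver hydride to the ketone through a chair-like bicyclic transition state, giving the 1,3-anti carbinol (ring C1) and placing the benzoate on the original hydroxyl (ring C9) in one operation.

Step 10
Reactants: 13 (4R,5S,6S,8Z)-11-[(tert-butyldimethylsilyl)oxy]-4-hydroxy-5-isopropyl-8-methylundec-8-en-2-yn-6-yl benzoate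
Product: 14 (2Z,4R,5S,6S,8Z)-2-[benzyl(dimethyl)silyl]-11-[(tert-butyldimethylsilyl)oxy]-4-hydroxy-5-isopropyl-8-methylundeca-2,8-dien-6-yl benzoate
Conditions: [Cp*Ru(MeCN)3]PF6 (5 mol %), BnMe2SiH (1.2 equiv), CH2Cl2, 0 °C to rt
Reagents that add atoms: benzyldimethylsilane, C[SiH](C)Cc1ccccc1
Why: Ruthenium-catalysed trans-hydrosilylation of the propargylic alcohol should add H and Si anti with silicon on the alkyne carbon distal to the carbinol, giving the Z alkenylsilane with silicon cis to the carbinol carbon.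

Step 11
Reactants: 14 (2Z,4R,5S,6S,8Z)-2-[benzyl(dimethyl)silyl]-11-[(tert-butyldimethylsilyl)oxy]-4-hydroxy-5-isopropyl-8-methylundeca-2,8-dien-6-yl benzoate
Product: 15 (2Z,4R,5R,6S,8Z)-4-acetoxy-2-[benzyl(dimethyl)silyl]-11-[(tert-butyldimethylsilyl)oxy]-5-isopropyl-8-methylundeca-2,8-dien-6-yl benzoate
Conditions: Ac2O, pyridine, DMAP (cat.), CH2Cl2, 0 °C to rt
Reagents that add atoms: acetic anhydride, CC(=O)OC(C)=O
Why: Acylation installs the ring C1 acetate and removes the free hydroxyl before the electrophilic iodination, so that iodoetherification cannot compete.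

Step 12
Reactants: 15 (2Z,4R,5R,6S,8Z)-4-acetoxy-2-[benzyl(dimethyl)silyl]-11-[(tert-butyldimethylsilyl)oxy]-5-isopropyl-8-methylundeca-2,8-dien-6-yl benzoate
Product: 16 (2Z,4R,5R,6S,8Z)-4-acetoxy-11-[(tert-butyldimethylsilyl)oxy]-2-iodo-5-isopropyl-8-methylundeca-2,8-dien-6-yl benzoate
Conditions: NIS (1.3 equiv), 2,6-lutidine, (CF3)2CHOH, 0 °C
Reagents that add atoms: N-iodosuccinimide, O=C1CCC(=O)N1I
Why: Iododesilylation: ipso attack of iodonium on the alkenylsilane, followed by loss of silicon from the β-silyl cation, should replace Si by I with retention, giving the Z alkenyl iodide with iodine cis to the acetoxy-bearing carbon.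

Step 13
Reactants: 16 (2Z,4R,5R,6S,8Z)-4-acetoxy-11-[(tert-butyldimethylsilyl)oxy]-2-iodo-5-isopropyl-8-methylundeca-2,8-dien-6-yl benzoate
Product: 17 (2Z,4R,5R,6S,8Z)-4-acetoxy-11-hydroxy-2-iodo-5-isopropyl-8-methylundeca-2,8-dien-6-yl benzoate
Conditions: HF·pyridine, THF/pyridine, 0 °C to rt
Reagents that add atoms: none
Why: Buffered fluoride cleavage of the primary silyl ether should leave both esters and the alkenyl iodide untouched, and the distant primary hydroxyl has no short path for acyl migration.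

Step 14
Reactants: 17 (2Z,4R,5R,6S,8Z)-4-acetoxy-11-hydroxy-2-iodo-5-isopropyl-8-methylundeca-2,8-dien-6-yl benzoate
Product: 18 (2Z,4R,5R,6S,8Z)-4-acetoxy-2-iodo-5-isopropyl-8-methyl-11-oxoundeca-2,8-dien-6-yl benzoate
Conditions: Dess–Martin periodinane, pyridine, CH2Cl2, 0 °C
Reagents that add atoms: none
Why: Dess–Martin oxidation under buffered, near-neutral conditions should give the β,γ-unsaturated aldehyde without migration of the Z alkene into conjugation; it is used at once.

Step 15
Reactants: 18 (2Z,4R,5R,6S,8Z)-4-acetoxy-2-iodo-5-isopropyl-8-methyl-11-oxoundeca-2,8-dien-6-yl benzoate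
Product: 19 (1S,2Z,4R,6Z,9S,10R)-1-acetoxy-4-hydroxy-10-isopropyl-3,7-dimethylcyclodeca-2,6-dien-9-yl benzoate
Conditions: CrCl2 (4 equiv), chiral oxazoline–sulfonamide ligand (4.4 equiv, enantiomer directing Si-face addition), Et3N (4.4 equiv), NiCl2 (cat.), THF/MeCN, slow addition of 18 to 0.003 M, rt
Reagents that add atoms: none
Why: Nickel(0) should insert into the C3–I bond with retention, the alkenyl group pass to chromium(III) and add 1,2 to the C4 aldehyde, the chromium alkoxide giving the free alcohol on work-up. The closest known reaction type is the Nozaki–Hiyama–Kishi macrocyclisation of an iodoalkene aldehyde, run here with a chiral sulfonamide ligand on chromium as in asymmetric Ni/Cr couplings. The ten-membered ring closes in a 10-exo-trig mode, the C3 nucleophile attacking the C4 carbonyl carbon with the oxygen exocyclic. The C4 stereocentre should be set under reagent control by the chiral chromium complex, which adds the alkenyl group to the Si face (R at C4); the substrate has no stereocentre next to the carbonyl, so its own bias is only conformational. The step needs retention of the Z C2=C3 geometry (trisubstituted alkenyl nickel and chromium species hold their configuration), addition to the aldehyde only (organochromium(III) reagents do not attack the acetate or benzoate) and no migration of the C6=C7 bond into conjugation (neutral medium). Ring closure over oligomerisation is secured by high dilution and by the two Z alkenes, which fold the chain.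

Compound list
1 | 3-methylanisole | COc1cccc(C)c1 | starting material
2 | 1-methoxy-5-methylcyclohexa-1,4-diene | COC1=CCC=C(C)C1 | intermediate
3 | methyl (Z)-3-methyl-6-oxohex-3-enoate (aldehyde ester, not isolated) | COC(=O)C/C(C)=C\CC=O | intermediate
4 | methyl (Z)-6-hydroxy-3-methylhex-3-enoate | COC(=O)C/C(C)=C\CCO | intermediate
5 | methyl (Z)-6-[(tert-butyldimethylsilyl)oxy]-3-methylhex-3-enoate | COC(=O)C/C(C)=C\CCO[Si](C)(C)C(C)(C)C | intermediate
6 | (Z)-6-[(tert-butyldimethylsilyl)oxy]-3-methylhex-3-enal | O=CC/C(C)=C\CCO[Si](C)(C)C(C)(C)C | intermediate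
7 | (R)-4-benzyl-1,3-thiazolidine-2-thione | S=C1N[C@H](Cc2ccccc2)CS1 | starting material
8 | 3-methylbutanoyl chloride | CC(C)CC(Cl)=O | starting material
9 | (R)-1-(4-benzyl-2-thioxo-1,3-thiazolidin-3-yl)-3-methylbutan-1-one | CC(C)CC(=O)N1[C@H](Cc2ccccc2)CSC1=S | intermediate
10 | (2R,3S,5Z)-1-[(R)-4-benzyl-2-thioxo-1,3-thiazolidin-3-yl]-8-[(tert-butyldimethylsilyl)oxy]-3-hydroxy-2-isopropyl-5-methyloct-5-en-1-one | S=C1SC[C@@H](Cc2ccccc2)N1C(=O)[C@H](C(C)C)[C@@H](O)C/C(C)=C\CCO[Si](C)(C)C(C)(C)C | intermediate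
11 | (2R,3S,5Z)-8-[(tert-butyldimethylsilyl)oxy]-3-hydroxy-2-isopropyl-N-methoxy-N,5-dimethyloct-5-enamide | CON(C)C(=O)[C@H](C(C)C)[C@@H](O)C/C(C)=C\CCO[Si](C)(C)C(C)(C)C | intermediate
12 | (5R,6S,8Z)-11-[(tert-butyldimethylsilyl)oxy]-6-hydroxy-5-isopropyl-8-methylundec-8-en-2-yn-4-one | CC#CC(=O)[C@H](C(C)C)[C@@H](O)C/C(C)=C\CCO[Si](C)(C)C(C)(C)C | intermediate
13 | (4R,5S,6S,8Z)-11-[(tert-butyldimethylsilyl)oxy]-4-hydroxy-5-isopropyl-8-methylundec-8-en-2-yn-6-yl benzoate | CC#C[C@H](O)[C@H](C(C)C)[C@@H](OC(=O)c1ccccc1)C/C(C)=C\CCO[Si](C)(C)C(C)(C)C | intermediate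
14 | (2Z,4R,5S,6S,8Z)-2-[benzyl(dimethyl)silyl]-11-[(tert-butyldimethylsilyl)oxy]-4-hydroxy-5-isopropyl-8-methylundeca-2,8-dien-6-yl benzoate | C/C([Si](C)(C)Cc1ccccc1)=C/[C@H](O)[C@H](C(C)C)[C@@H](OC(=O)c1ccccc1)C/C(C)=C\CCO[Si](C)(C)C(C)(C)C | intermediate
15 | (2Z,4R,5R,6S,8Z)-4-acetoxy-2-[benzyl(dimethyl)silyl]-11-[(tert-butyldimethylsilyl)oxy]-5-isopropyl-8-methylundeca-2,8-dien-6-yl benzoate | C/C([Si](C)(C)Cc1ccccc1)=C/[C@H](OC(C)=O)[C@H](C(C)C)[C@@H](OC(=O)c1ccccc1)C/C(C)=C\CCO[Si](C)(C)C(C)(C)C | intermediate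
16 | (2Z,4R,5R,6S,8Z)-4-acetoxy-11-[(tert-butyldimethylsilyl)oxy]-2-iodo-5-isopropyl-8-methylundeca-2,8-dien-6-yl benzoate | C/C(I)=C/[C@H](OC(C)=O)[C@H](C(C)C)[C@@H](OC(=O)c1ccccc1)C/C(C)=C\CCO[Si](C)(C)C(C)(C)C | intermediate
17 | (2Z,4R,5R,6S,8Z)-4-acetoxy-11-hydroxy-2-iodo-5-isopropyl-8-methylundeca-2,8-dien-6-yl benzoate | C/C(I)=C/[C@H](OC(C)=O)[C@H](C(C)C)[C@@H](OC(=O)c1ccccc1)C/C(C)=C\CCO | intermediate
18 | (2Z,4R,5R,6S,8Z)-4-acetoxy-2-iodo-5-isopropyl-8-methyl-11-oxoundeca-2,8-dien-6-yl benzoate | C/C(I)=C/[C@H](OC(C)=O)[C@H](C(C)C)[C@@H](OC(=O)c1ccccc1)C/C(C)=C\CC=O | intermediate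
19 | (1S,2Z,4R,6Z,9S,10R)-1-acetoxy-4-hydroxy-10-isopropyl-3,7-dimethylcyclodeca-2,6-dien-9-yl benzoate (CNP0125882.1) | CC(=O)O[C@H]1/C=C(/C)[C@H](O)C/C=C(/C)C[C@H](OC(=O)c2ccccc2)[C@H]1C(C)C | target

Total step count: 15. Longest linear sequence: 14 steps (steps 1–4 and 6–15).

Steps most likely to fail

1. Step 15 (key step). The facial preference imposed by the chromium ligand may be opposed by the conformational bias of the folding chain, giving poor selectivity at C4. Fallback: from 18, the ring is closed with ligand-free CrCl2/NiCl2 in DMSO at high dilution, which should give 19 together with its C4 epimer, (1S,2Z,4S,6Z,9S,10R)-1-acetoxy-4-hydroxy-10-isopropyl-3,7-dimethylcyclodeca-2,6-dien-9-yl benzoate F1. The mixture is oxidised with MnO2 (or Dess–Martin periodinane) to the ring enone (1S,2Z,6Z,9S,10R)-1-acetoxy-10-isopropyl-3,7-dimethyl-4-oxocyclodeca-2,6-dien-9-yl benzoate F2. Reduction of F2 with (S)-2-methyl-CBS-oxazaborolidine and catecholborane at −78 °C, the alkenyl group acting as the large substituent, should give the (4R)-alcohol. The detour sets out from 18 and comes back at 19.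

2. Step 12. Electrophilic iodine may attack the trisubstituted C6=C7 alkene (ring numbering), with participation of the neighbouring benzoate, in competition with the alkenylsilane. Fallback: the iodine is introduced through an alkenylaluminium species before any ester is present; this detour also avoids the Evans–Tishchenko step. From 12, silylation (TESOTf, 2,6-lutidine, −78 °C) should give the 6-O-triethylsilyl ether of 12 F3. Noyori transfer hydrogenation with the (R,R)-TsDPEN ruthenium catalyst in i-PrOH should give the (4R)-propargylic alcohol F4 under catalyst control. Red-Al (THF, 0 °C) followed by I2 (−78 °C) should effect trans-hydroalumination with aluminium on the distal carbon and give the (Z)-iodo allylic alcohol F5. Acetylation (Ac2O, pyridine, DMAP) gives the acetate F6, selective removal of the triethylsilyl group (PPTS, MeOH, 0 °C) gives the C6 alcohol F7, and benzoylation (BzCl, pyridine, DMAP) returns to the route. The detour sets out from 12 and comes back at 16.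

3. Step 6. The β,γ-unsaturated aldehyde 6 may isomerise into conjugation (with loss of the Z geometry) under the amine base and titanium Lewis acid before the C–C bond forms. Fallback: a boron enolate aldol, which exposes the aldehyde to neither free amine nor a strong Lewis acid. Commercial (R)-4-benzyloxazolidin-2-one is acylated with 8 (n-BuLi, THF, −78 °C) to (R)-4-benzyl-3-(3-methylbutanoyl)oxazolidin-2-one F8. Enolisation with Bu2BOTf/i-Pr2NEt (CH2Cl2, −78 °C) and addition of 6 should give the Evans syn adduct (R)-4-benzyl-3-[(2R,3S,5Z)-8-[(tert-butyldimethylsilyl)oxy]-3-hydroxy-2-isopropyl-5-methyloct-5-enoyl]oxazolidin-2-one F9. Transamination with Me3Al/MeONHMe·HCl then gives the Weinreb amide. The detour sets out from 6 and 8 and comes back at 11.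

Further compounds
F1 | step 15 | (1S,2Z,4S,6Z,9S,10R)-1-acetoxy-4-hydroxy-10-isopropyl-3,7-dimethylcyclodeca-2,6-dien-9-yl benzoate (C4 epimer of 19) | CC(=O)O[C@H]1/C=C(/C)[C@@H](O)C/C=C(/C)C[C@H](OC(=O)c2ccccc2)[C@H]1C(C)C
F2 | step 15 | (1S,2Z,6Z,9S,10R)-1-acetoxy-10-isopropyl-3,7-dimethyl-4-oxocyclodeca-2,6-dien-9-yl benzoate | CC(=O)O[C@H]1/C=C(/C)C(=O)C/C=C(/C)C[C@H](OC(=O)c2ccccc2)[C@H]1C(C)C
F3 | step 12 | (5R,6S,8Z)-11-[(tert-butyldimethylsilyl)oxy]-5-isopropyl-8-methyl-6-[(triethylsilyl)oxy]undec-8-en-2-yn-4-one | CC#CC(=O)[C@H](C(C)C)[C@@H](O[Si](CC)(CC)CC)C/C(C)=C\CCO[Si](C)(C)C(C)(C)C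
F4 | step 12 | (4R,5S,6S,8Z)-11-[(tert-butyldimethylsilyl)oxy]-5-isopropyl-8-methyl-6-[(triethylsilyl)oxy]undec-8-en-2-yn-4-ol | CC#C[C@H](O)[C@H](C(C)C)[C@@H](O[Si](CC)(CC)CC)C/C(C)=C\CCO[Si](C)(C)C(C)(C)C
F5 | step 12 | (2Z,4R,5S,6S,8Z)-11-[(tert-butyldimethylsilyl)oxy]-2-iodo-5-isopropyl-8-methyl-6-[(triethylsilyl)oxy]undeca-2,8-dien-4-ol | C/C(I)=C/[C@H](O)[C@H](C(C)C)[C@@H](O[Si](CC)(CC)CC)C/C(C)=C\CCO[Si](C)(C)C(C)(C)C
F6 | step 12 | (2Z,4R,5S,6S,8Z)-11-[(tert-butyldimethylsilyl)oxy]-2-iodo-5-isopropyl-8-methyl-6-[(triethylsilyl)oxy]undeca-2,8-dien-4-yl acetate | C/C(I)=C/[C@H](OC(C)=O)[C@H](C(C)C)[C@@H](O[Si](CC)(CC)CC)C/C(C)=C\CCO[Si](C)(C)C(C)(C)C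
F7 | step 12 | (2Z,4R,5R,6S,8Z)-11-[(tert-butyldimethylsilyl)oxy]-6-hydroxy-2-iodo-5-isopropyl-8-methylundeca-2,8-dien-4-yl acetate | C/C(I)=C/[C@H](OC(C)=O)[C@H](C(C)C)[C@@H](O)C/C(C)=C\CCO[Si](C)(C)C(C)(C)C
F8 | step 6 | (R)-4-benzyl-3-(3-methylbutanoyl)oxazolidin-2-one | CC(C)CC(=O)N1[C@H](Cc2ccccc2)COC1=O
F9 | step 6 | (R)-4-benzyl-3-[(2R,3S,5Z)-8-[(tert-butyldimethylsilyl)oxy]-3-hydroxy-2-isopropyl-5-methyloct-5-enoyl]oxazolidin-2-one | O=C1OC[C@@H](Cc2ccccc2)N1C(=O)[C@H](C(C)C)[C@@H](O)C/C(C)=C\CCO[Si](C)(C)C(C)(C)C
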